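Everything rests on making the cis-2-aryl-3-(hydroxymethyl)dihydrobenzofuran from a six-membered precursor. The five ring atoms O1, C2, C3, C3a and C7a plus the carbon hanging from C3 are the six atoms of a chroman-4-one pyranone ring, so extruding the carbonyl carbon from that ring gives the target ring with its side carbon already in place. Irradiating an enantiopure 3-diazoflavanone in methanol does this in one operation: the ring-aryl carbon migrates to C3 (new C3–C3a bond), the ketene is captured as the methyl ester, and protonation anti to the C2 aryl leaves C2–H and C3–H cis. The precursor bears a benzyl-protected syringyl group at C2 and a benzoate-protected hydroxypropyl chain at C6.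

Key step: step 8

Assumption: (S)-t-BuPyOx is taken to deliver the aryl group to the chromone face that gives the 2R flavanone, by analogy with its sense on cyclic enones; should the sense be opposite, (R)-t-BuPyOx is used instead.

Abbreviations: TBS = tert-butyldimethylsilyl, TBSO = tert-butyldimethylsilyloxy, 9-BBN = 9-borabicyclo[3.3.1]nonane, p-ABSA = 4-acetamidobenzenesulfonyl azide.

Step 1
Reactants: 1 1-(2-hydroxy-3-methoxyphenyl)ethan-1-one
Product: 2 1-(5-bromo-2-hydroxy-3-methoxyphenyl)ethan-1-one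
Conditions: NBS (1.05 equiv), MeCN, 0 °C to rt
Reagents that add atoms: N-bromosuccinimide, O=C1CCC(=O)N1Br
Why: Electrophilic aromatic bromination, in which the phenol directs the halogen to its para position, the only ring position that is also meta to the deactivating acetyl group, so one regioisomer is expected.

Step 2
Reactants: 2 1-(5-bromo-2-hydroxy-3-methoxyphenyl)ethan-1-one; 3 N,N-dimethylformamide dimethyl acetal
Product: 5 6-bromo-8-methoxy-4H-chromen-4-one, via enaminone 4 (not isolated)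
Conditions: 3 (2 equiv), toluene, 100 °C; then conc. HCl, CH2Cl2, rt
Reagents that add atoms: none
Why: Standard enaminone chromone synthesis, in which the amide acetal condenses with the methyl ketone and acid then drives intramolecular addition of the phenol oxygen with loss of dimethylamine to close the γ-pyrone.

Step 3
Reactants: 5 6-bromo-8-methoxy-4H-chromen-4-one; 6 prop-2-en-1-yl benzoate
Product: 8 3-(8-methoxy-4-oxo-4H-chromen-6-yl)propyl benzoate, via alkylborane 7 (not isolated)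
Conditions: 6, 9-BBN, THF, 0 °C to rt; then 5, PdCl2(dppf) (5 mol %), K3PO4, DMF, 50 °C
Reagents that add atoms: none
Why: Anti-Markovnikov hydroboration of the terminal alkene followed by B-alkyl Suzuki–Miyaura coupling at the aryl bromide under the ester-tolerant phosphate/DMF protocol; the chain oxygen is carried as a benzoate because it has no α-hydrogens and ignores acid and fluoride, so it should pass steps 6 to 8 untouched.

Step 4
Reactants: 9 4-bromo-2,6-dimethoxyphenol
Product: 10 2-(benzyloxy)-5-bromo-1,3-dimethoxybenzene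
Conditions: BnBr, K2CO3, DMF, rt
Reagents that add atoms: benzyl bromide, BrCc1ccccc1
Why: Williamson ether synthesis on an acidic, if hindered, 2,6-dimethoxyphenol with a reactive benzylic halide.

Step 5
Reactants: 10 2-(benzyloxy)-5-bromo-1,3-dimethoxybenzene
Product: 13 [4-(benzyloxy)-3,5-dimethoxyphenyl]boronic acid, via aryllithium 11 (not isolated), via lithium arylborate 12 (not isolated)
Conditions: n-BuLi, THF, −78 °C; B(OiPr)3, −78 °C to rt; 1 M HCl
Reagents that add atoms: triisopropyl borate, CC(C)OB(OC(C)C)OC(C)C; water, O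
Why: Bromine–lithium exchange, borate trapping and hydrolysis is the standard route to an arylboronic acid, and the benzyl ether is inert to the aryllithium at −78 °C.

Step 6
Reactants: 8 3-(8-methoxy-4-oxo-4H-chromen-6-yl)propyl benzoate; 13 [4-(benzyloxy)-3,5-dimethoxyphenyl]boronic acid
Product: 14 3-[(2R)-2-[4-(benzyloxy)-3,5-dimethoxyphenyl]-8-methoxy-4-oxo-3,4-dihydro-2H-chromen-6-yl]propyl benzoate
Conditions: Pd(OCOCF3)2 (5 mol %), (S)-t-BuPyOx (6 mol %), NH4PF6 (30 mol %), H2O (5 equiv), ClCH2CH2Cl, 60 °C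
Reagents that add atoms: none
Why: Pd(II)/pyridine-oxazoline asymmetric conjugate addition of an arylboronic acid to a chromone (transmetalation, enantiodetermining carbopalladation of C2=C3 on the face left open by the tert-butyl group of the ligand, protonolysis of the palladium enolate), which sets C2 as R and tolerates water, esters and benzyl ethers.

Step 7
Reactants: 14 3-[(2R)-2-[4-(benzyloxy)-3,5-dimethoxyphenyl]-8-methoxy-4-oxo-3,4-dihydro-2H-chromen-6-yl]propyl benzoate
Product: 17 3-[(2S)-2-[4-(benzyloxy)-3,5-dimethoxyphenyl]-3-diazo-8-methoxy-4-oxo-3,4-dihydro-2H-chromen-6-yl]propyl benzoate, via lithium enolate 15 (not isolated), via trifluoroacetyl ketone 16 (not isolated)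
Conditions: LiHMDS (1.1 equiv), THF, −78 °C; CF3CO2CH2CF3 (1.2 equiv), −78 °C; aq. HCl work-up; then p-ABSA, Et3N, H2O (1 equiv), MeCN, 0 °C to rt
Reagents that add atoms: 4-acetamidobenzenesulfonyl azide, CC(=O)Nc1ccc(cc1)S(=O)(=O)N=[N+]=[N-]
Why: Detrifluoroacetylative diazo transfer (Regitz-type) in which kinetic C3 enolisation at −78 °C and immediate Claisen trifluoroacetylation activate C3 so that the sulfonyl azide delivers N2 under mild amine base, keeping the free enolate too short-lived for E1cB opening of the pyranone ring; the spatial arrangement at C2 is unchanged and only its descriptor switches to S because the diazo carbon now outranks the aryl group.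

Step 8
Reactants: 17 3-[(2S)-2-[4-(benzyloxy)-3,5-dimethoxyphenyl]-3-diazo-8-methoxy-4-oxo-3,4-dihydro-2H-chromen-6-yl]propyl benzoate
Product: 19 methyl (2R,3S)-5-[3-(benzoyloxy)propyl]-2-[4-(benzyloxy)-3,5-dimethoxyphenyl]-7-methoxy-2,3-dihydro-1-benzofuran-3-carboxylate (2-aryl cis to ester), via ketene 18 (not isolated)
Conditions: hν (365 nm LED), MeOH–CH2Cl2 (4:1), −20 °C, N2
Reagents that add atoms: methanol, CO
Why: Excitation of the s-cis-locked cyclic diazoketone expels N2 with concerted 1,2-shift of the ring-aryl carbon C4a from the carbonyl carbon to C3, giving a 3-(oxomethylidene)dihydrobenzofuran (ketene) that methanol converts into the ester enol and then the ester. The closest known reaction type is the photochemical Wolff ring contraction of cyclic 2-diazo-1-ketones, established for benzo-fused diazoketones. The five-membered ring O1–C2–C3–C3a–C7a is closed by ring contraction, that is by the 1,2-migration that forms C3–C3a inside the existing six-membered ring, not by an end-to-end cyclisation. The new C3 stereocentre should be set by kinetic protonation of the exocyclic ester enol, which is flat at C3 and shielded on one face by the C2 aryl group, so the proton arrives anti to the aryl and the ester ends cis to it (2R,3S) while C2 is untouched. The step needs facial selectivity in this protonation and chemoselectivity for the Wolff shift over 1,2-hydride shift (flavone) and O–H insertion; the first is secured by the neighbouring aryl group on the nearly planar ring together with a neutral, cold medium that cannot epimerise the cis ester, the second by the enforced s-cis geometry and direct photolysis without metal carbenoids.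

Step 9
Reactants: 19 methyl (2R,3S)-5-[3-(benzoyloxy)propyl]-2-[4-(benzyloxy)-3,5-dimethoxyphenyl]-7-methoxy-2,3-dihydro-1-benzofuran-3-carboxylate
Product: 20 3-[(2R,3R)-2-[4-(benzyloxy)-3,5-dimethoxyphenyl]-3-(hydroxymethyl)-7-methoxy-2,3-dihydro-1-benzofuran-5-yl]propan-1-ol
Conditions: DIBAL-H (6 equiv), CH2Cl2, −78 to −40 °C; Rochelle salt
Reagents that add atoms: none
Why: DIBAL-H reduction of the methyl ester to the primary alcohol with concurrent reductive removal of the benzoate; the cold, non-basic hydride should leave the epimerisable cis C3 centre intact, and after reduction C3 is no longer acidic.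

Step 10
Reactants: 20 3-[(2R,3R)-2-[4-(benzyloxy)-3,5-dimethoxyphenyl]-3-(hydroxymethyl)-7-methoxy-2,3-dihydro-1-benzofuran-5-yl]propan-1-ol
Product: 21 (2R,3R)-2-[4-(benzyloxy)-3,5-dimethoxyphenyl]-7-methoxy-3-[(TBSO)methyl]-5-[3-(TBSO)propyl]-2,3-dihydro-1-benzofuran
Conditions: TBSCl (2.5 equiv), imidazole, DMF, rt
Reagents that add atoms: tert-butyldimethylsilyl chloride, CC(C)(C)[Si](C)(C)Cl
Why: Imidazole-promoted silylation of both primary alcohols in one operation.

Step 11
Reactants: 21 (2R,3R)-2-[4-(benzyloxy)-3,5-dimethoxyphenyl]-7-methoxy-3-[(TBSO)methyl]-5-[3-(TBSO)propyl]-2,3-dihydro-1-benzofuran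
Product: 22 4-[(2R,3R)-7-methoxy-3-[(TBSO)methyl]-5-[3-(TBSO)propyl]-2,3-dihydro-1-benzofuran-2-yl]-2,6-dimethoxyphenol
Conditions: H2 (1 atm), 10% Pd/C, EtOAc, rt
Reagents that add atoms: none
Why: Hydrogenolysis of the benzyl aryl ether, which under neutral conditions at 1 atm should be much faster than cleavage of the ring C2–O bond and leaves silyl ethers untouched.

Step 12
Reactants: 23 methyl (4R)-2,2-dimethyl-1,3-dioxolane-4-carboxylate
Product: 24 methyl (2R)-2,3-dihydroxypropanoate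
Conditions: Dowex 50W-X8 (H+), MeOH, rt
Reagents that add atoms: none
Why: Acid-catalysed transketalisation to methanol frees the diol without touching the methyl ester or the stereocentre.

Step 13
Reactants: 24 methyl (2R)-2,3-dihydroxypropanoate
Product: 25 methyl (2R)-2-hydroxy-3-(TBSO)propanoate
Conditions: TBSCl (1.05 equiv), imidazole, CH2Cl2, 0 °C
Reagents that add atoms: tert-butyldimethylsilyl chloride, CC(C)(C)[Si](C)(C)Cl
Why: Sterically controlled monosilylation of the primary hydroxyl in preference to the hindered, hydrogen-bonded α-hydroxy ester OH.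

Step 14
Reactants: 22 4-[(2R,3R)-7-methoxy-3-[(TBSO)methyl]-5-[3-(TBSO)propyl]-2,3-dihydro-1-benzofuran-2-yl]-2,6-dimethoxyphenol; 25 methyl (2R)-2-hydroxy-3-(TBSO)propanoate
Product: 26 methyl (2S)-2-{4-[(2R,3R)-7-methoxy-3-[(TBSO)methyl]-5-[3-(TBSO)propyl]-2,3-dihydro-1-benzofuran-2-yl]-2,6-dimethoxyphenoxy}-3-(TBSO)propanoate
Conditions: PPh3, DIAD, THF, 0 °C to rt
Reagents that add atoms: none
Why: Mitsunobu etherification in which the phenol displaces the activated α-hydroxy ester oxygen in an SN2 step with inversion, turning the 2R alcohol into the 2S aryl ether (C2 of the propanediol unit), a reaction known for 2,6-dimethoxyphenols with lactate-type esters.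

Step 15
Reactants: 26 methyl (2S)-2-{4-[(2R,3R)-7-methoxy-3-[(TBSO)methyl]-5-[3-(TBSO)propyl]-2,3-dihydro-1-benzofuran-2-yl]-2,6-dimethoxyphenoxy}-3-(TBSO)propanoate
Product: 27 (2S)-2-{4-[(2R,3R)-7-methoxy-3-[(TBSO)methyl]-5-[3-(TBSO)propyl]-2,3-dihydro-1-benzofuran-2-yl]-2,6-dimethoxyphenoxy}-3-(TBSO)propanal
Conditions: DIBAL-H (1.2 equiv), toluene, −78 °C; MeOH, then Rochelle salt
Reagents that add atoms: none
Why: Partial DIBAL-H reduction, in which the chelated aluminium hemiacetal of an α-alkoxy ester survives at −78 °C and releases the aldehyde only on work-up, which also limits epimerisation of the α-aryloxy centre.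

Step 16
Reactants: 28 4-bromo-2-methoxyphenol
Product: 29 (4-bromo-2-methoxyphenoxy)(tert-butyl)dimethylsilane
Conditions: TBSCl, imidazole, DMF, rt
Reagents that add atoms: tert-butyldimethylsilyl chloride, CC(C)(C)[Si](C)(C)Cl
Why: Routine phenol silylation, so that the derived aryllithium carries no acidic proton and the group leaves in the final fluoride step.

Step 17
Reactants: 27 (2S)-2-{4-[(2R,3R)-7-methoxy-3-[(TBSO)methyl]-5-[3-(TBSO)propyl]-2,3-dihydro-1-benzofuran-2-yl]-2,6-dimethoxyphenoxy}-3-(TBSO)propanal; 29 (4-bromo-2-methoxyphenoxy)(tert-butyl)dimethylsilane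
Product: 31 (1R,2S)-1-[3-methoxy-4-(TBSO)phenyl]-2-{4-[(2R,3R)-7-methoxy-3-[(TBSO)methyl]-5-[3-(TBSO)propyl]-2,3-dihydro-1-benzofuran-2-yl]-2,6-dimethoxyphenoxy}-3-(TBSO)propan-1-ol, via aryllithium 30 (not isolated)
Conditions: 29, n-BuLi, THF, −78 °C; then 27, −78 °C; aq. NH4Cl
Reagents that add atoms: none
Why: 1,2-Addition of an aryllithium to an α-aryloxy aldehyde under non-chelating conditions (Li, THF, −78 °C), where in the polar Felkin–Anh transition state the bulky, electronegative aryloxy group lies anti to the incoming nucleophile, which passes the α-hydrogen, so the anti (erythro) 1R,2S alcohol should predominate.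

Step 18
Reactants: 31 (1R,2S)-1-[3-methoxy-4-(TBSO)phenyl]-2-{4-[(2R,3R)-7-methoxy-3-[(TBSO)methyl]-5-[3-(TBSO)propyl]-2,3-dihydro-1-benzofuran-2-yl]-2,6-dimethoxyphenoxy}-3-(TBSO)propan-1-ol
Product: 32 (1R,2S)-1-(4-hydroxy-3-methoxyphenyl)-2-{4-[(2R,3R)-3-(hydroxymethyl)-5-(3-hydroxypropyl)-7-methoxy-2,3-dihydro-1-benzofuran-2-yl]-2,6-dimethoxyphenoxy}propane-1,3-diol (CNP0301567.1)
Conditions: TBAF (6 equiv), AcOH (6 equiv), THF, 0 °C to rt
Reagents that add atoms: none
Why: Fluoride cleavage of the three alkyl and one aryl silyl ethers, with acetic acid buffering to keep the p-hydroxybenzyl alcohol and the cis dihydrobenzofuran away from phenoxide-driven quinone methide chemistry.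

Compound list

1 | 1-(2-hydroxy-3-methoxyphenyl)ethan-1-one | CC(=O)c1cccc(OC)c1O | starting material
2 | 1-(5-bromo-2-hydroxy-3-methoxyphenyl)ethan-1-one | CC(=O)c1cc(Br)cc(OC)c1O | intermediate
3 | N,N-dimethylformamide dimethyl acetal | COC(OC)N(C)C | starting material
4 | (E)-1-(5-bromo-2-hydroxy-3-methoxyphenyl)-3-(dimethylamino)prop-2-en-1-one | CN(C)/C=C/C(=O)c1cc(Br)cc(OC)c1O | intermediate
5 | 6-bromo-8-methoxy-4H-chromen-4-one | COc1cc(Br)cc2c(=O)ccoc12 | intermediate
6 | prop-2-en-1-yl benzoate (allyl benzoate) | C=CCOC(=O)c1ccccc1 | starting material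
7 | 3-(9-borabicyclo[3.3.1]nonan-9-yl)propyl benzoate | O=C(OCCCB1C2CCCC1CCC2)c1ccccc1 | intermediate
8 | 3-(8-methoxy-4-oxo-4H-chromen-6-yl)propyl benzoate | COc1cc(CCCOC(=O)c3ccccc3)cc2c(=O)ccoc12 | intermediate
9 | 4-bromo-2,6-dimethoxyphenol | COc1cc(Br)cc(OC)c1O | starting material
10 | 2-(benzyloxy)-5-bromo-1,3-dimethoxybenzene | COc1cc(Br)cc(OC)c1OCc1ccccc1 | intermediate
11 | [4-(benzyloxy)-3,5-dimethoxyphenyl]lithium | [Li]c1cc(OC)c(OCc2ccccc2)c(OC)c1 | intermediate
12 | lithium [4-(benzyloxy)-3,5-dimethoxyphenyl]tris(propan-2-yloxy)borate | [Li+].CC(C)O[B-](OC(C)C)(OC(C)C)c1cc(OC)c(OCc2ccccc2)c(OC)c1 | intermediate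
13 | [4-(benzyloxy)-3,5-dimethoxyphenyl]boronic acid | OB(O)c1cc(OC)c(OCc2ccccc2)c(OC)c1 | intermediate
14 | 3-[(2R)-2-[4-(benzyloxy)-3,5-dimethoxyphenyl]-8-methoxy-4-oxo-3,4-dihydro-2H-chromen-6-yl]propyl benzoate | c1ccccc1COc2c(OC)cc([C@@H]3Oc4c(OC)cc(CCCOC(=O)c5ccccc5)cc4C(=O)C3)cc2OC | intermediate
15 | lithium (2R)-6-[3-(benzoyloxy)propyl]-2-[4-(benzyloxy)-3,5-dimethoxyphenyl]-8-methoxy-2H-chromen-4-olate | c1ccccc1COc2c(OC)cc([C@@H]3Oc4c(OC)cc(CCCOC(=O)c5ccccc5)cc4C(O[Li])=C3)cc2OC | intermediate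
16 | 3-[(2R)-2-[4-(benzyloxy)-3,5-dimethoxyphenyl]-8-methoxy-4-oxo-3-(trifluoroacetyl)-3,4-dihydro-2H-chromen-6-yl]propyl benzoate (C3 not assigned; enolised) | c1ccccc1COc2c(OC)cc([C@@H]3Oc4c(OC)cc(CCCOC(=O)c5ccccc5)cc4C(=O)C3C(=O)C(F)(F)F)cc2OC | intermediate
17 | 3-[(2S)-2-[4-(benzyloxy)-3,5-dimethoxyphenyl]-3-diazo-8-methoxy-4-oxo-3,4-dihydro-2H-chromen-6-yl]propyl benzoate | c1ccccc1COc2c(OC)cc([C@@H]3Oc4c(OC)cc(CCCOC(=O)c5ccccc5)cc4C(=O)C3=[N+]=[N-])cc2OC | intermediate
18 | 3-[(2S)-2-[4-(benzyloxy)-3,5-dimethoxyphenyl]-7-methoxy-3-(oxomethylidene)-2,3-dihydro-1-benzofuran-5-yl]propyl benzoate | c1ccccc1COc2c(OC)cc([C@@H]3Oc4c(OC)cc(CCCOC(=O)c5ccccc5)cc4C3=C=O)cc2OC | intermediate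
19 | methyl (2R,3S)-5-[3-(benzoyloxy)propyl]-2-[4-(benzyloxy)-3,5-dimethoxyphenyl]-7-methoxy-2,3-dihydro-1-benzofuran-3-carboxylate | c1ccccc1COc2c(OC)cc([C@@H]3Oc4c(OC)cc(CCCOC(=O)c5ccccc5)cc4[C@@H]3C(=O)OC)cc2OC | intermediate
20 | 3-[(2R,3R)-2-[4-(benzyloxy)-3,5-dimethoxyphenyl]-3-(hydroxymethyl)-7-methoxy-2,3-dihydro-1-benzofuran-5-yl]propan-1-ol | c1ccccc1COc2c(OC)cc([C@@H]3Oc4c(OC)cc(CCCO)cc4[C@@H]3CO)cc2OC | intermediate
21 | (2R,3R)-2-[4-(benzyloxy)-3,5-dimethoxyphenyl]-7-methoxy-3-[(TBSO)methyl]-5-[3-(TBSO)propyl]-2,3-dihydro-1-benzofuran | c1ccccc1COc2c(OC)cc([C@@H]3Oc4c(OC)cc(CCCO[Si](C)(C)C(C)(C)C)cc4[C@@H]3CO[Si](C)(C)C(C)(C)C)cc2OC | intermediate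
22 | 4-[(2R,3R)-7-methoxy-3-[(TBSO)methyl]-5-[3-(TBSO)propyl]-2,3-dihydro-1-benzofuran-2-yl]-2,6-dimethoxyphenol | Oc1c(OC)cc([C@@H]2Oc3c(OC)cc(CCCO[Si](C)(C)C(C)(C)C)cc3[C@@H]2CO[Si](C)(C)C(C)(C)C)cc1OC | intermediate
23 | methyl (4R)-2,2-dimethyl-1,3-dioxolane-4-carboxylate | COC(=O)[C@H]1COC(C)(C)O1 | starting material
24 | methyl (2R)-2,3-dihydroxypropanoate | COC(=O)[C@H](O)CO | intermediate
25 | methyl (2R)-2-hydroxy-3-(TBSO)propanoate | COC(=O)[C@H](O)CO[Si](C)(C)C(C)(C)C | intermediate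
26 | methyl (2S)-2-{4-[(2R,3R)-7-methoxy-3-[(TBSO)methyl]-5-[3-(TBSO)propyl]-2,3-dihydro-1-benzofuran-2-yl]-2,6-dimethoxyphenoxy}-3-(TBSO)propanoate | COC(=O)[C@H](CO[Si](C)(C)C(C)(C)C)Oc1c(OC)cc([C@@H]2Oc3c(OC)cc(CCCO[Si](C)(C)C(C)(C)C)cc3[C@@H]2CO[Si](C)(C)C(C)(C)C)cc1OC | intermediate
27 | (2S)-2-{4-[(2R,3R)-7-methoxy-3-[(TBSO)methyl]-5-[3-(TBSO)propyl]-2,3-dihydro-1-benzofuran-2-yl]-2,6-dimethoxyphenoxy}-3-(TBSO)propanal | O=C[C@H](CO[Si](C)(C)C(C)(C)C)Oc1c(OC)cc([C@@H]2Oc3c(OC)cc(CCCO[Si](C)(C)C(C)(C)C)cc3[C@@H]2CO[Si](C)(C)C(C)(C)C)cc1OC | intermediate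
28 | 4-bromo-2-methoxyphenol | COc1cc(Br)ccc1O | starting material
29 | (4-bromo-2-methoxyphenoxy)(tert-butyl)dimethylsilane | COc1cc(Br)ccc1O[Si](C)(C)C(C)(C)C | intermediate
30 | [3-methoxy-4-(TBSO)phenyl]lithium | [Li]c1ccc(O[Si](C)(C)C(C)(C)C)c(OC)c1 | intermediate
31 | (1R,2S)-1-[3-methoxy-4-(TBSO)phenyl]-2-{4-[(2R,3R)-7-methoxy-3-[(TBSO)methyl]-5-[3-(TBSO)propyl]-2,3-dihydro-1-benzofuran-2-yl]-2,6-dimethoxyphenoxy}-3-(TBSO)propan-1-ol | COc1cc([C@@H](O)[C@H](CO[Si](C)(C)C(C)(C)C)Oc2c(OC)cc([C@@H]3Oc4c(OC)cc(CCCO[Si](C)(C)C(C)(C)C)cc4[C@@H]3CO[Si](C)(C)C(C)(C)C)cc2OC)ccc1O[Si](C)(C)C(C)(C)C | intermediate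
32 | (1R,2S)-1-(4-hydroxy-3-methoxyphenyl)-2-{4-[(2R,3R)-3-(hydroxymethyl)-5-(3-hydroxypropyl)-7-methoxy-2,3-dihydro-1-benzofuran-2-yl]-2,6-dimethoxyphenoxy}propane-1,3-diol | COc1cc([C@@H](O)[C@H](CO)Oc2c(OC)cc([C@@H]3Oc4c(OC)cc(CCCO)cc4[C@@H]3CO)cc2OC)ccc1O | target

Total step count: 18. Longest linear sequence: 13 steps (1, 2, 3, 6, 7, 8, 9, 10, 11, 14, 15, 17, 18).

Steps most likely to fail

1. Step 8. The ester enol may be protonated with too little facial bias, giving the trans ester, or the excited diazoketone may be diverted into 1,2-hydride shift and O–H insertion. The fallback builds the same cis ester by closing C2–C3 instead of C3–C3a, through the known enantioselective, cis-selective Rh(II)-catalysed intramolecular C–H insertion of an aryldiazoacetate. It sets out from 28 (and uses 7 and 10) and comes back to the route at 19. Aryllithium 11, made from 10, is quenched with paraformaldehyde to give [4-(benzyloxy)-3,5-dimethoxyphenyl]methanol F1. B-Alkyl Suzuki coupling of 28 with borane 7 (Pd(OAc)2/SPhos, K3PO4, THF) gives 3-(4-hydroxy-3-methoxyphenyl)propyl benzoate F2, and iodination ortho to the phenol (NIS, MeCN) gives 3-(4-hydroxy-3-iodo-5-methoxyphenyl)propyl benzoate F3. Mitsunobu etherification of F3 with F1 gives 3-[4-{[4-(benzyloxy)-3,5-dimethoxyphenyl]methoxy}-3-iodo-5-methoxyphenyl]propyl benzoate F4. Palladium-catalysed coupling of the aryl iodide with methyl diazoacetate (Pd(PPh3)4, Ag2CO3, Et3N, toluene) gives methyl 2-[5-[3-(benzoyloxy)propyl]-2-{[4-(benzyloxy)-3,5-dimethoxyphenyl]methoxy}-3-methoxyphenyl]-2-diazoacetate F5. Rh2(S-PTTL)4, or its enantiomer if that is the one delivering 2R,3S, in toluene at −60 °C should insert the carbenoid into the benzylic C–H bond and give 19.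

2. Step 17. The aryllithium may add with poor Felkin–Anh discrimination if lithium is chelated by the aryloxy and methoxy oxygens, giving the C1 epimer, and the α-aryloxy aldehyde may enolise. The fallback sets C1 by hydride delivery instead of C–C bond formation. It sets out from 31, taken as its mixture with the C1 epimer, and comes back at 31. Dess–Martin oxidation (NaHCO3, CH2Cl2) of the mixture gives (2S)-1-[3-methoxy-4-(TBSO)phenyl]-2-{4-[(2R,3R)-7-methoxy-3-[(TBSO)methyl]-5-[3-(TBSO)propyl]-2,3-dihydro-1-benzofuran-2-yl]-2,6-dimethoxyphenoxy}-3-(TBSO)propan-1-one F6. Reduction with Zn(BH4)2 in Et2O at −30 °C, with zinc chelated between the carbonyl and the α-aryloxy oxygen, should deliver hydride to the face that gives the anti (1R,2S) alcohol 31.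

3. Step 7. The C3 lithium enolate, or the enolate of the derived 1,3-diketone, may expel the ring phenoxide (E1cB opening to the 2'-hydroxychalcone), and re-closure would erode the C2 configuration. The fallback avoids any metal enolate. It sets out from 14 and comes back at 17. Condensation of 14 with 3 (neat, 80 °C) gives 3-[(2S)-2-[4-(benzyloxy)-3,5-dimethoxyphenyl]-3-[(dimethylamino)methylidene]-8-methoxy-4-oxo-3,4-dihydro-2H-chromen-6-yl]propyl benzoate F7 (alkene geometry not assigned). Diazo transfer to this enaminone with p-ABSA (CH2Cl2, rt) proceeds by cycloaddition and fragmentation, releasing an N-sulfonylformamidine, and should give 17.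

Further compounds

F1 | step 8 | [4-(benzyloxy)-3,5-dimethoxyphenyl]methanol | OCc1cc(OC)c(OCc2ccccc2)c(OC)c1
F2 | step 8 | 3-(4-hydroxy-3-methoxyphenyl)propyl benzoate | O=C(OCCCc1ccc(O)c(OC)c1)c1ccccc1
F3 | step 8 | 3-(4-hydroxy-3-iodo-5-methoxyphenyl)propyl benzoate | O=C(OCCCc1cc(I)c(O)c(OC)c1)c1ccccc1
F4 | step 8 | 3-[4-{[4-(benzyloxy)-3,5-dimethoxyphenyl]methoxy}-3-iodo-5-methoxyphenyl]propyl benzoate | O=C(OCCCc1cc(I)c(OCc2cc(OC)c(OCc3ccccc3)c(OC)c2)c(OC)c1)c1ccccc1
F5 | step 8 | methyl 2-[5-[3-(benzoyloxy)propyl]-2-{[4-(benzyloxy)-3,5-dimethoxyphenyl]methoxy}-3-methoxyphenyl]-2-diazoacetate | COC(=O)C(=[N+]=[N-])c1cc(CCCOC(=O)c2ccccc2)cc(OC)c1OCc1cc(OC)c(OCc2ccccc2)c(OC)c1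
F6 | step 17 | (2S)-1-[3-methoxy-4-(TBSO)phenyl]-2-{4-[(2R,3R)-7-methoxy-3-[(TBSO)methyl]-5-[3-(TBSO)propyl]-2,3-dihydro-1-benzofuran-2-yl]-2,6-dimethoxyphenoxy}-3-(TBSO)propan-1-one | COc1cc(C(=O)[C@H](CO[Si](C)(C)C(C)(C)C)Oc2c(OC)cc([C@@H]3Oc4c(OC)cc(CCCO[Si](C)(C)C(C)(C)C)cc4[C@@H]3CO[Si](C)(C)C(C)(C)C)cc2OC)ccc1O[Si](C)(C)C(C)(C)C
F7 | step 7 | 3-[(2S)-2-[4-(benzyloxy)-3,5-dimethoxyphenyl]-3-[(dimethylamino)methylidene]-8-methoxy-4-oxo-3,4-dihydro-2H-chromen-6-yl]propyl benzoate | c1ccccc1COc2c(OC)cc([C@@H]3Oc4c(OC)cc(CCCOC(=O)c5ccccc5)cc4C(=O)C3=CN(C)C)cc2OC
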